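**Assumption:** the sense of induction of Rh2(R-PTAD)4 in step 7 and of the (R)-benzyloxazolidinone in step 12 is as written; if either proves opposite, the antipodal catalyst or auxiliary (both commercial) is used. The route is a design on paper and has not been run.

**Legend.** Ring A is the resorcinol ring fused into the indane, ring B the resorcinol ring on C3 of the dihydrobenzofuran, ring C the benzo ring of the dihydrobenzofuran. C7a/C8a, C7b/C8b and C7c/C8c are the two sp3 carbons of the three resveratrol units (C7 carries the 4-oxyphenyl group). DBF = (2R,3R)-3-(3,5-dimethoxyphenyl)-6-methoxy-2-(4-methoxyphenyl)-2,3-dihydro-1-benzofuran-4-yl. Target configuration: C7a R, C8a S, C7b R, C8b R, C7c R, C8c R.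

## Retrosynthetic overview

1. Target 38 ⇐ octamethyl ether 37 ⇐ carbinol 36: the eight-membered ring is closed last by Friedel–Crafts alkylation (C7c to ring B).
2. 36 ⇐ aldehyde 35 ⇐ all-cis indane 32 (cis-hydrogenation of indene 31, then epimerisation of C8c) ⇐ indanone 28 (Friedel–Crafts acylation onto ring A).
3. 28 ⇐ Michael adduct 23: the key C8a–C8c bond joins Evans imide 21 (ring A unit) to nitroalkene 17 (dihydrobenzofuran unit).
4. 17 ⇐ trans-dihydrobenzofuran 12, from enantioselective Rh-carbene C–H insertion of benzophenone-derived hydrazone 9 ⇐ 1-bromo-3,5-dimethoxybenzene 1.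
5. Ring order: dihydrobenzofuran, then the indane five-membered ring, then the eight-membered ring.

## Route

Step 1
Reactants: 1 1-bromo-3,5-dimethoxybenzene
Product: 2 2-bromo-4,6-dimethoxybenzaldehyde
Conditions: POCl3, DMF, 0 → 90 °C; aq. NaOAc
Reagents that add atoms: N,N-dimethylformamide CN(C)C=O; water O
Why: Vilsmeier–Haack formylation occurs ortho to Br and para to OMe, the position less hindered than the one between the two methoxy groups.

Step 2
Reactants: 2 2-bromo-4,6-dimethoxybenzaldehyde; 1 1-bromo-3,5-dimethoxybenzene (as Grignard precursor)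
Product: 4 racemic (2-bromo-4,6-dimethoxyphenyl)(3,5-dimethoxyphenyl)methanol, via Grignard reagent 3 (not isolated)
Conditions: 1, Mg, THF, reflux; then 2, THF, 0 °C → rt; aq. NH4Cl
Reagents that add atoms: none
Why: Grignard addition to an aldehyde; the aryl bromide of 2 does not exchange with an arylmagnesium reagent.

Step 3
Reactants: 4 diaryl carbinol
Product: 5 (2-bromo-4,6-dimethoxyphenyl)(3,5-dimethoxyphenyl)methanone
Conditions: Dess–Martin periodinane, NaHCO3, CH2Cl2, rt
Reagents that add atoms: none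
Why: Dess–Martin oxidation of a doubly benzylic alcohol, which removes the provisional stereocentre.

Step 4
Reactants: 5 benzophenone
Product: 6 (2-bromo-6-hydroxy-4-methoxyphenyl)(3,5-dimethoxyphenyl)methanone
Conditions: BCl3 (1.5 equiv), CH2Cl2, −78 → 0 °C
Reagents that add atoms: none
Why: Chelation-directed Lewis-acid ether cleavage removes only the methyl ether ortho to the carbonyl group.

Step 5
Reactants: 6 hydroxybenzophenone; 7 4-methoxybenzyl chloride
Product: 8 {2-bromo-4-methoxy-6-[(4-methoxybenzyl)oxy]phenyl}(3,5-dimethoxyphenyl)methanone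
Conditions: K2CO3, NaI (cat.), DMF, 60 °C
Reagents that add atoms: none
Why: Williamson etherification installs the benzylic CH2 that becomes C7b with its 4-methoxyphenyl group.

Step 6
Reactants: 8 benzyl ether ketone
Product: 9 hydrazone of 8
Conditions: N2H4·H2O (excess), AcOH (cat.), EtOH, 90 °C, sealed tube
Reagents that add atoms: hydrazine NN
Why: Hydrazone condensation, driven by excess hydrazine and heat because the ketone is di-ortho-substituted.

Step 7
Reactants: 9 hydrazone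
Product: 11 cis-(2S,3R)-4-bromo-dihydrobenzofuran, via diazo compound 10 (not isolated)
Conditions: MnO2, CH2Cl2, rt; filter; Rh2(R-PTAD)4 (1 mol %), CH2Cl2, 0 °C → rt
Reagents that add atoms: none
Why: Hydrazone dehydrogenation then intramolecular Rh-carbene C–H insertion into the activated benzylic C–H of the ether closes the dihydrobenzofuran; the chiral dirhodium carboxylate sets C8b (C3) as R, with cis as the kinetic diastereomer.

Step 8
Reactants: 11 cis-dihydrobenzofuran
Product: 12 trans-(2R,3R)-4-bromo-dihydrobenzofuran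
Conditions: CF3CO2H (5 equiv), CH2Cl2, 0 °C → rt
Reagents that add atoms: none
Why: Acid-mediated epimerisation at C2 by reversible ionisation of the 4-methoxybenzylic C–O bond gives the thermodynamic trans isomer, so C7b (R) is set relative to the untouched C8b.

Step 9
Reactants: 12 trans-bromide
Product: 14 DBF-carbaldehyde, via aryllithium 13 (not isolated)
Conditions: n-BuLi, THF, −78 °C; DMF, −78 → 0 °C; aq. NH4Cl
Reagents that add atoms: N,N-dimethylformamide CN(C)C=O
Why: Bromine–lithium exchange followed by Bouveault formylation; low temperature keeps the adjacent benzylic C–H intact.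

Step 10
Reactants: 14 DBF-carbaldehyde; 15 nitromethane
Product: 17 (E)-nitroalkene, via nitro alcohol 16 (not isolated)
Conditions: KOt-Bu (10 mol %), MeNO2/THF, 0 °C; then MsCl, i-Pr2NEt, CH2Cl2, 0 °C
Reagents that add atoms: none
Why: Henry reaction then mesylation and E1cB elimination gives the conjugated E-nitroalkene under conditions free of strong acid.

Step 11
Reactants: 18 3,5-dimethoxyphenylacetic acid; 19 (R)-4-benzyl-1,3-oxazolidin-2-one
Product: 21 (R)-4-benzyl-3-[(3,5-dimethoxyphenyl)acetyl]-1,3-oxazolidin-2-one, via mixed anhydride 20 (not isolated)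
Conditions: t-BuCOCl, Et3N, THF, −20 °C; then 19, LiCl, −20 °C → rt
Reagents that add atoms: none
Why: N-acylation of the Evans auxiliary through the mixed pivalic anhydride.

Step 12
Reactants: 21 Evans imide; 17 nitroalkene
Product: 23 Michael adduct (C3 epimers), via chlorotitanium enolate 22 (not isolated)
Conditions: TiCl4 (1.05 equiv), i-Pr2NEt (1.1 equiv), CH2Cl2, −78 °C; then 17, −78 → −20 °C; aq. NH4Cl
Reagents that add atoms: none
Why: Auxiliary-controlled Michael addition of the chelated Z-enolate to the nitroalkene forms the C8a–C8c bond; attack anti to the benzyl group sets C8c as the (2R)-acyl centre, while C8a is uncontrolled and becomes sp2 in step 17.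

Step 13
Reactants: 23 Michael adduct
Product: 24 (2R)-2-(3,5-dimethoxyphenyl)-3-(DBF)-4-nitrobutan-1-ol
Conditions: LiBH4, H2O (1 equiv), Et2O/THF, 0 °C
Reagents that add atoms: none
Why: Reductive cleavage of the N-acyl oxazolidinone; the nitro group is inert to borohydride.

Step 14
Reactants: 24 nitro alcohol
Product: 25 pivalate of 24
Conditions: t-BuCOCl, pyridine, DMAP (cat.), CH2Cl2, 0 °C → rt
Reagents that add atoms: pivaloyl chloride CC(C)(C)C(Cl)=O
Why: Acylation; a pivalate is chosen because its oxygen is too poorly nucleophilic to lactonise onto the acid chloride of step 16.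

Step 15
Reactants: 25 nitro pivalate
Product: 26 (3R)-3-(3,5-dimethoxyphenyl)-2-(DBF)-4-(pivaloyloxy)butanoic acid
Conditions: NaNO2 (3 equiv), AcOH (10 equiv), DMSO, 35 °C
Reagents that add atoms: sodium nitrite [Na+].[O-]N=O
Why: Nef-type oxidation of a primary nitroalkane to the carboxylic acid via the nitrolic acid; weakly acidic conditions spare the ester and the dihydrobenzofuran.

Step 16
Reactants: 26 carboxylic acid
Product: 28 indanone (C2 epimers), via acid chloride 27 (not isolated)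
Conditions: (COCl)2, DMF (cat.), CH2Cl2, 0 °C → rt; then SnCl4 (1.1 equiv), CH2Cl2, −78 → −20 °C
Reagents that add atoms: none
Why: Intramolecular Friedel–Crafts acylation closes the five-membered ring at the ring A position ortho and para to the methoxy groups, faster than seven-ring closure onto ring B.

Step 17
Reactants: 28 indanone; 29 4-methoxyphenylmagnesium bromide
Product: 31 (1S)-indene, via tertiary indanol 30 (not isolated)
Conditions: CeCl3, THF, −78 °C, 29 (3 equiv), −78 → 0 °C; aq. NH4Cl; then TsOH·H2O (5 mol %), CH2Cl2, rt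
Reagents that add atoms: none
Why: CeCl3-promoted Grignard 1,2-addition suppresses enolisation and E1 dehydration gives the tetrasubstituted C7a=C8a alkene; acid cannot move the alkene toward C8c because a cation at C8a is not stabilised by the meta oxygens of ring C.

Step 18
Reactants: 31 indene
Product: 32 all-cis (1R,2R,3R)-indane pivalate
Conditions: H2 (50 bar), Pd(OH)2/C, EtOAc/EtOH, 40 °C
Reagents that add atoms: none
Why: Heterogeneous catalytic hydrogenation adds both hydrogens syn from the face opposite the CH2OPiv group at C8c, setting C7a (R) and C8a with the two aryl groups cis.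

Step 19
Reactants: 32 indane pivalate
Product: 33 all-cis indanyl methanol
Conditions: i-Bu2AlH (3 equiv), CH2Cl2, −78 °C; aq. potassium sodium tartrate
Reagents that add atoms: none
Why: Reductive ester cleavage; no other reducible group is present.

Step 20
Reactants: 33 primary alcohol
Product: 35 (1S,2R,3R)-indane-1-carbaldehyde, via all-cis aldehyde 34 (not isolated)
Conditions: Dess–Martin periodinane, NaHCO3, CH2Cl2, 0 °C → rt; then DBU (0.5 equiv), CH2Cl2, rt
Reagents that add atoms: none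
Why: Dess–Martin oxidation then base-mediated enolisation of the benzylic aldehyde epimerises C8c away from the crowded all-cis array to the thermodynamic isomer, formyl trans to ring C, which is the target configuration.

Step 21
Reactants: 35 aldehyde; 29 4-methoxyphenylmagnesium bromide
Product: 36 secondary benzylic carbinol (C7c epimers)
Conditions: 29 (2 equiv), THF, −78 → 0 °C; aq. NH4Cl
Reagents that add atoms: none
Why: Grignard addition; the carbinol configuration does not matter because C7c is ionised in the next step.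

Step 22
Reactants: 36 carbinol
Product: 37 octamethyl ether of the target
Conditions: BF3·OEt2 (2 equiv), CH2Cl2 (2 mM), −78 → −30 °C
Reagents that add atoms: none
Why: Intramolecular Friedel–Crafts alkylation by the 4-methoxybenzylic cation at the ring B position ortho and para to methoxy closes the eight-membered ring. The cation adopts the A(1,3)-minimised rotamer (C8c–H eclipsing the anisyl side) and ring B, tethered through ring C on C8a, can reach only the face syn to C8a, which gives C7c as R. The trans disposition of ring C and C7c disfavours five-ring closure onto ring C.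

Step 23
Reactants: 37 octamethyl ether
Product: 38 target
Conditions: BBr3 (20 equiv), CH2Cl2, −78 °C → rt; MeOH, then H2O
Reagents that add atoms: none
Why: Lewis-acid cleavage of the eight aryl methyl ethers; the cyclic benzylic ether survives because any opening re-closes to the trans-dihydrobenzofuran.

## Compound list

1 | 1-bromo-3,5-dimethoxybenzene | COc1cc(Br)cc(OC)c1 | starting material
2 | 2-bromo-4,6-dimethoxybenzaldehyde | COc1cc(OC)c(C=O)c(Br)c1 | intermediate
3 | 3,5-dimethoxyphenylmagnesium bromide | COc1cc(OC)cc([Mg]Br)c1 | intermediate (not isolated)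
4 | racemic (2-bromo-4,6-dimethoxyphenyl)(3,5-dimethoxyphenyl)methanol | COc1cc(OC)c(C(O)c2cc(OC)cc(OC)c2)c(Br)c1 | intermediate
5 | (2-bromo-4,6-dimethoxyphenyl)(3,5-dimethoxyphenyl)methanone | COc1cc(OC)c(C(=O)c2cc(OC)cc(OC)c2)c(Br)c1 | intermediate
6 | (2-bromo-6-hydroxy-4-methoxyphenyl)(3,5-dimethoxyphenyl)methanone | COc1cc(O)c(C(=O)c2cc(OC)cc(OC)c2)c(Br)c1 | intermediate
7 | 4-methoxybenzyl chloride | COc1ccc(CCl)cc1 | starting material
8 | {2-bromo-4-methoxy-6-[(4-methoxybenzyl)oxy]phenyl}(3,5-dimethoxyphenyl)methanone | COc1ccc(COc2cc(OC)cc(Br)c2C(=O)c2cc(OC)cc(OC)c2)cc1 | intermediate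
9 | hydrazone of 8 (E/Z mixture) | COc1ccc(COc2cc(OC)cc(Br)c2C(=NN)c2cc(OC)cc(OC)c2)cc1 | intermediate
10 | 1-bromo-2-[diazo(3,5-dimethoxyphenyl)methyl]-5-methoxy-3-[(4-methoxybenzyl)oxy]benzene | COc1ccc(COc2cc(OC)cc(Br)c2C(=[N+]=[N-])c2cc(OC)cc(OC)c2)cc1 | intermediate (not isolated)
11 | (2S,3R)-4-bromo-3-(3,5-dimethoxyphenyl)-6-methoxy-2-(4-methoxyphenyl)-2,3-dihydro-1-benzofuran (cis) | COc1ccc(cc1)[C@H]1Oc2cc(OC)cc(Br)c2[C@H]1c1cc(OC)cc(OC)c1 | intermediate
12 | (2R,3R)-4-bromo-3-(3,5-dimethoxyphenyl)-6-methoxy-2-(4-methoxyphenyl)-2,3-dihydro-1-benzofuran (trans) | COc1ccc(cc1)[C@@H]1Oc2cc(OC)cc(Br)c2[C@H]1c1cc(OC)cc(OC)c1 | intermediate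
13 | [(2R,3R)-3-(3,5-dimethoxyphenyl)-6-methoxy-2-(4-methoxyphenyl)-2,3-dihydro-1-benzofuran-4-yl]lithium | COc1ccc(cc1)[C@@H]1Oc2cc(OC)cc([Li])c2[C@H]1c1cc(OC)cc(OC)c1 | intermediate (not isolated)
14 | (2R,3R)-3-(3,5-dimethoxyphenyl)-6-methoxy-2-(4-methoxyphenyl)-2,3-dihydro-1-benzofuran-4-carbaldehyde | COc1ccc(cc1)[C@@H]1Oc2cc(OC)cc(C=O)c2[C@H]1c1cc(OC)cc(OC)c1 | intermediate
15 | nitromethane | C[N+](=O)[O-] | starting material
16 | 1-(DBF)-2-nitroethanol (carbinol epimers) | COc1ccc(cc1)[C@@H]1Oc2cc(OC)cc(C(O)C[N+](=O)[O-])c2[C@H]1c1cc(OC)cc(OC)c1 | intermediate (not isolated)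
17 | (2R,3R)-3-(3,5-dimethoxyphenyl)-6-methoxy-2-(4-methoxyphenyl)-4-[(E)-2-nitroethenyl]-2,3-dihydro-1-benzofuran | COc1ccc(cc1)[C@@H]1Oc2cc(OC)cc(/C=C/[N+](=O)[O-])c2[C@H]1c1cc(OC)cc(OC)c1 | intermediate
18 | 3,5-dimethoxyphenylacetic acid | COc1cc(CC(=O)O)cc(OC)c1 | starting material
19 | (R)-4-benzyl-1,3-oxazolidin-2-one | O=C1N[C@H](Cc2ccccc2)CO1 | starting material
20 | (3,5-dimethoxyphenyl)acetic pivalic anhydride | COc1cc(CC(=O)OC(=O)C(C)(C)C)cc(OC)c1 | intermediate (not isolated)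
21 | (R)-4-benzyl-3-[(3,5-dimethoxyphenyl)acetyl]-1,3-oxazolidin-2-one | COc1cc(CC(=O)N2[C@H](Cc3ccccc3)COC2=O)cc(OC)c1 | intermediate
22 | trichlorotitanium (Z)-enolate of 21 | COc1cc(/C=C(\O[Ti](Cl)(Cl)Cl)N2[C@H](Cc3ccccc3)COC2=O)cc(OC)c1 | intermediate (not isolated)
23 | (4R)-4-benzyl-3-[(2R)-2-(3,5-dimethoxyphenyl)-3-(DBF)-4-nitrobutanoyl]-1,3-oxazolidin-2-one (C3 epimers, inconsequential) | O=C(N1[C@H](Cc2ccccc2)COC1=O)[C@@H](c1cc(OC)cc(OC)c1)C(C[N+](=O)[O-])c1cc(OC)cc2c1[C@@H](c1cc(OC)cc(OC)c1)[C@H](c1ccc(OC)cc1)O2 | intermediate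
24 | (2R)-2-(3,5-dimethoxyphenyl)-3-(DBF)-4-nitrobutan-1-ol (C3 epimers) | OC[C@@H](c1cc(OC)cc(OC)c1)C(C[N+](=O)[O-])c1cc(OC)cc2c1[C@@H](c1cc(OC)cc(OC)c1)[C@H](c1ccc(OC)cc1)O2 | intermediate
25 | (2R)-2-(3,5-dimethoxyphenyl)-3-(DBF)-4-nitrobutyl pivalate (C3 epimers) | CC(C)(C)C(=O)OC[C@@H](c1cc(OC)cc(OC)c1)C(C[N+](=O)[O-])c1cc(OC)cc2c1[C@@H](c1cc(OC)cc(OC)c1)[C@H](c1ccc(OC)cc1)O2 | intermediate
26 | (3R)-3-(3,5-dimethoxyphenyl)-2-(DBF)-4-(pivaloyloxy)butanoic acid (C2 epimers) | CC(C)(C)C(=O)OC[C@@H](c1cc(OC)cc(OC)c1)C(C(=O)O)c1cc(OC)cc2c1[C@@H](c1cc(OC)cc(OC)c1)[C@H](c1ccc(OC)cc1)O2 | intermediate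
27 | acid chloride of 26 | CC(C)(C)C(=O)OC[C@@H](c1cc(OC)cc(OC)c1)C(C(Cl)=O)c1cc(OC)cc2c1[C@@H](c1cc(OC)cc(OC)c1)[C@H](c1ccc(OC)cc1)O2 | intermediate (not isolated)
28 | [(1R)-4,6-dimethoxy-3-oxo-2-(DBF)-2,3-dihydro-1H-inden-1-yl]methyl pivalate (C2 epimers) | CC(C)(C)C(=O)OC[C@H]1c2cc(OC)cc(OC)c2C(=O)C1c1cc(OC)cc2c1[C@@H](c1cc(OC)cc(OC)c1)[C@H](c1ccc(OC)cc1)O2 | intermediate
29 | 4-methoxyphenylmagnesium bromide (commercial THF solution) | COc1ccc([Mg]Br)cc1 | starting material
30 | [(1R)-3-hydroxy-4,6-dimethoxy-3-(4-methoxyphenyl)-2-(DBF)-2,3-dihydro-1H-inden-1-yl]methyl pivalate (diastereomers) | CC(C)(C)C(=O)OC[C@H]1c2cc(OC)cc(OC)c2C(O)(c2ccc(OC)cc2)C1c1cc(OC)cc2c1[C@@H](c1cc(OC)cc(OC)c1)[C@H](c1ccc(OC)cc1)O2 | intermediate (not isolated)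
31 | [(1S)-4,6-dimethoxy-3-(4-methoxyphenyl)-2-(DBF)-1H-inden-1-yl]methyl pivalate | CC(C)(C)C(=O)OC[C@H]1c2cc(OC)cc(OC)c2C(c2ccc(OC)cc2)=C1c1cc(OC)cc2c1[C@@H](c1cc(OC)cc(OC)c1)[C@H](c1ccc(OC)cc1)O2 | intermediate
32 | [(1R,2R,3R)-4,6-dimethoxy-3-(4-methoxyphenyl)-2-(DBF)-2,3-dihydro-1H-inden-1-yl]methyl pivalate (all-cis) | CC(C)(C)C(=O)OC[C@H]1c2cc(OC)cc(OC)c2[C@@H](c2ccc(OC)cc2)[C@H]1c1cc(OC)cc2c1[C@@H](c1cc(OC)cc(OC)c1)[C@H](c1ccc(OC)cc1)O2 | intermediate
33 | [(1R,2R,3R)-4,6-dimethoxy-3-(4-methoxyphenyl)-2-(DBF)-2,3-dihydro-1H-inden-1-yl]methanol (all-cis) | OC[C@H]1c2cc(OC)cc(OC)c2[C@@H](c2ccc(OC)cc2)[C@H]1c1cc(OC)cc2c1[C@@H](c1cc(OC)cc(OC)c1)[C@H](c1ccc(OC)cc1)O2 | intermediate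
34 | (1R,2R,3R)-4,6-dimethoxy-3-(4-methoxyphenyl)-2-(DBF)-2,3-dihydro-1H-indene-1-carbaldehyde (all-cis) | O=C[C@H]1c2cc(OC)cc(OC)c2[C@@H](c2ccc(OC)cc2)[C@H]1c1cc(OC)cc2c1[C@@H](c1cc(OC)cc(OC)c1)[C@H](c1ccc(OC)cc1)O2 | intermediate (not isolated)
35 | (1S,2R,3R)-4,6-dimethoxy-3-(4-methoxyphenyl)-2-(DBF)-2,3-dihydro-1H-indene-1-carbaldehyde (1,2-trans, 2,3-cis) | O=C[C@@H]1c2cc(OC)cc(OC)c2[C@@H](c2ccc(OC)cc2)[C@H]1c1cc(OC)cc2c1[C@@H](c1cc(OC)cc(OC)c1)[C@H](c1ccc(OC)cc1)O2 | intermediate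
36 | (4-methoxyphenyl)[(1S,2R,3R)-4,6-dimethoxy-3-(4-methoxyphenyl)-2-(DBF)-2,3-dihydro-1H-inden-1-yl]methanol (carbinol epimers) | COc1ccc(cc1)C(O)[C@@H]1c2cc(OC)cc(OC)c2[C@@H](c2ccc(OC)cc2)[C@H]1c1cc(OC)cc2c1[C@@H](c1cc(OC)cc(OC)c1)[C@H](c1ccc(OC)cc1)O2 | intermediate
37 | octamethyl ether of the target | COc1ccc([C@@H]2c3c(OC)cc(OC)cc3[C@H]3[C@H](c4ccc(OC)cc4)c4c(OC)cc(OC)cc4[C@@H]4c5c(cc(OC)cc5[C@H]23)O[C@H]4c2ccc(OC)cc2)cc1 | intermediate
38 | target | Oc1ccc([C@@H]2c3c(O)cc(O)cc3[C@H]3[C@H](c4ccc(O)cc4)c4c(O)cc(O)cc4[C@@H]4c5c(cc(O)cc5[C@H]23)O[C@H]4c2ccc(O)cc2)cc1 | target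

## Summary

Total steps: 23. Longest linear sequence: 22 (steps 1–10, then 12–23; step 11 is a one-step branch).

**Steps most likely to fail**

Step 7. The diazo carbon is flanked by two ortho substituents, so hydrazone oxidation and C–H insertion may be slow and the selectivity lower than for simpler substrates. The fallback sets out from phenol 6. Acylation with 4-methoxybenzoyl chloride (Et3N, DMAP) gives 3-bromo-2-(3,5-dimethoxybenzoyl)-5-methoxyphenyl 4-methoxybenzoate F1. Keto-ester McMurry coupling with low-valent titanium (TiCl3, Zn, DME, reflux) gives 4-bromo-3-(3,5-dimethoxyphenyl)-6-methoxy-2-(4-methoxyphenyl)-1-benzofuran F2. Ionic hydrogenation (Et3SiH, CF3CO2H) reduces the furan ring to the racemic trans-dihydrobenzofuran, that is 12 together with its (2S,3S)-enantiomer F3. Preparative chromatography on a chiral phase then returns the route at 12.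

Step 18. The tetrasubstituted, doubly aryl-substituted alkene is very hindered, and forcing conditions risk hydrogenolysis of the benzylic C–O bond of the dihydrobenzofuran.

Step 22. The C7c cation can lose H8c to give an exocyclic stilbene, which would re-protonate and close a five-membered ring onto ring C. Eight-ring closure is also entropically slow, and the dihydrobenzofuran is acid-sensitive. The fallback sets out from aldehyde 35 and uses a quinone methide as the electrophile under near-neutral conditions. The reagent [4-(tert-butyldimethylsilyloxy)phenyl]lithium F4 (from the commercial aryl bromide and n-BuLi, THF, −78 °C) is added to 35 and the alkoxide is trapped with Ac2O to give the benzylic acetate F5. Bu4NF buffered with AcOH (THF, −40 °C) triggers desilylation and 1,6-elimination to the para-quinone methide F6. In (CF3)2CHOH at 0 °C, ring B adds 1,6 to it (vinylogous Friedel–Crafts, same facial logic as step 22) to give the ring-closed heptamethyl ether monophenol F7. O-Methylation (MeI, K2CO3, acetone) returns the route at 37.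

## Further compounds

F1 | step 7 | 3-bromo-2-(3,5-dimethoxybenzoyl)-5-methoxyphenyl 4-methoxybenzoate | COc1ccc(cc1)C(=O)Oc1cc(OC)cc(Br)c1C(=O)c1cc(OC)cc(OC)c1
F2 | step 7 | 4-bromo-3-(3,5-dimethoxyphenyl)-6-methoxy-2-(4-methoxyphenyl)-1-benzofuran | COc1ccc(cc1)-c1oc2cc(OC)cc(Br)c2c1-c1cc(OC)cc(OC)c1
F3 | step 7 | (2S,3S)-4-bromo-3-(3,5-dimethoxyphenyl)-6-methoxy-2-(4-methoxyphenyl)-2,3-dihydro-1-benzofuran (enantiomer of 12, formed with 12 as the racemate) | COc1ccc(cc1)[C@H]1Oc2cc(OC)cc(Br)c2[C@@H]1c1cc(OC)cc(OC)c1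
F4 | step 22 | [4-(tert-butyldimethylsilyloxy)phenyl]lithium | CC(C)(C)[Si](C)(C)Oc1ccc([Li])cc1
F5 | step 22 | [4-(tert-butyldimethylsilyloxy)phenyl][(1S,2R,3R)-4,6-dimethoxy-3-(4-methoxyphenyl)-2-(DBF)-2,3-dihydro-1H-inden-1-yl]methyl acetate (epimers at the acetoxy carbon) | CC(=O)OC(c1ccc(O[Si](C)(C)C(C)(C)C)cc1)[C@@H]1c2cc(OC)cc(OC)c2[C@@H](c2ccc(OC)cc2)[C@H]1c1cc(OC)cc2c1[C@@H](c1cc(OC)cc(OC)c1)[C@H](c1ccc(OC)cc1)O2
F6 | step 22 | 4-{[(1S,2S,3R)-4,6-dimethoxy-3-(4-methoxyphenyl)-2-(DBF)-2,3-dihydro-1H-inden-1-yl]methylidene}cyclohexa-2,5-dien-1-one | O=C1C=CC(=C[C@@H]2c3cc(OC)cc(OC)c3[C@@H](c3ccc(OC)cc3)[C@H]2c2cc(OC)cc3c2[C@@H](c2cc(OC)cc(OC)c2)[C@H](c2ccc(OC)cc2)O3)C=C1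
F7 | step 22 | heptamethyl ether of the target with a free 4-hydroxyphenyl group at C7c | COc1ccc([C@@H]2c3c(OC)cc(OC)cc3[C@H]3[C@H](c4ccc(O)cc4)c4c(OC)cc(OC)cc4[C@@H]4c5c(cc(OC)cc5[C@H]23)O[C@H]4c2ccc(OC)cc2)cc1
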